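**Plan**

- Ring labels: A is the phenol ring whose aryloxy carbon lies para to its benzylic carbon; B is the meta-linked ring on the ring A oxygen; C is the para-linked ring; D is the phenol ring whose hydroxyl lies para to its benzylic carbon. Enabling feature: the ether carbon of ring C has a C–H carbon on each side, so one of them can carry a nitro group ortho to a fluorine and later be returned to C–H.
- Retrosynthesis cuts, in order: the two O–CH3 bonds; the ring C C–H (back to C–NO2); the macrocyclic O(ring D)–C(ring C) bond; the two CH2–CH2 bonds (as Wittig alkenes); the O(ring B)–C(ring A) ether bond.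
- Forward: SNAr joins rings A and B; a first Wittig reaction adds ring D and a second adds the fluoronitro ring C; diimide saturates both alkenes; the ring D phenol is freed; SNAr closes the only ring (20-membered); the nitro group is excised; both methyl ethers are cleaved.
- Stereochemistry: the target has no stereocentre, and the alkene geometry from the Wittig steps disappears on reduction.

Key step: step 12

Remark: both Wittig steps are expected to give E/Z mixtures, so the SMILES of 10, 11, 12, 14 and 15 carry no alkene descriptor; both double bonds are saturated in step 10.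

**Route**

Step 1
Reactants: 1 3-hydroxybenzyl alcohol; 2 4-fluoro-3-methoxybenzaldehyde
Product: 3 4-[3-(hydroxymethyl)phenoxy]-3-methoxybenzaldehyde
Conditions: K2CO3, DMF, 120 °C
Reagents that add atoms: none
Why: Nucleophilic aromatic substitution (SNAr) in which the para formyl group stabilises the Meisenheimer intermediate, and carbonate deprotonates only the phenol of 1, so the diaryl ether should form at the phenolic oxygen and not at the benzylic alcohol.

Step 2
Reactants: 4 isovanillin (3-hydroxy-4-methoxybenzaldehyde)
Product: 5 4-methoxy-3-(methoxymethoxy)benzaldehyde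
Conditions: MOMCl, K2CO3, acetone, reflux
Reagents that add atoms: chloromethyl methyl ether, COCCl
Why: Williamson-type O-alkylation of the phenoxide by the reactive alpha-chloro ether gives the MOM acetal, which tolerates the basic, reducing and phosphine steps ahead and is later removed by acid without touching nitro, fluoride or methyl ethers.

Step 3
Reactants: 5 4-methoxy-3-(methoxymethoxy)benzaldehyde
Product: 6 [4-methoxy-3-(methoxymethoxy)phenyl]methanol
Conditions: NaBH4, MeOH, 0 °C
Reagents that add atoms: none
Why: Borohydride reduction of the aryl aldehyde gives the benzylic alcohol and leaves the acetal and the methyl ether untouched.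

Step 4
Reactants: 6 [4-methoxy-3-(methoxymethoxy)phenyl]methanol
Product: 7 4-(bromomethyl)-1-methoxy-2-(methoxymethoxy)benzene
Conditions: CBr4, PPh3, CH2Cl2, 0 °C (used crude)
Reagents that add atoms: carbon tetrabromide, BrC(Br)(Br)Br
Why: Appel reaction, in which bromide displaces the alkoxyphosphonium ion under neutral conditions that spare the acid-labile MOM group.

Step 5
Reactants: 7 4-(bromomethyl)-1-methoxy-2-(methoxymethoxy)benzene
Product: 8 [4-methoxy-3-(methoxymethoxy)benzyl]triphenylphosphonium bromide
Conditions: PPh3, toluene, 100 °C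
Reagents that add atoms: triphenylphosphine, c1ccc(cc1)P(c1ccccc1)c1ccccc1
Why: SN2 quaternisation of triphenylphosphine by the reactive benzylic bromide, the salt being expected to precipitate from toluene.

Step 6
Reactants: 8 [4-methoxy-3-(methoxymethoxy)benzyl]triphenylphosphonium bromide; 3 4-[3-(hydroxymethyl)phenoxy]-3-methoxybenzaldehyde
Product: 10 [3-(2-methoxy-4-{2-[4-methoxy-3-(methoxymethoxy)phenyl]ethenyl}phenoxy)phenyl]methanol (E/Z mixture), via phosphorus ylide 9 (not isolated)
Conditions: KOtBu, THF, 0 °C; then 3, 0 °C to rt
Reagents that add atoms: none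
Why: Wittig olefination in which the semi-stabilised benzylic ylide adds to the aryl aldehyde and the oxaphosphetane collapses to the stilbene, the benzylic alcohol of 3 being far less acidic than the phosphonium salt and therefore a spectator.

Step 7
Reactants: 10 ring D–ring A stilbene alcohol
Product: 11 1-(bromomethyl)-3-(2-methoxy-4-{2-[4-methoxy-3-(methoxymethoxy)phenyl]ethenyl}phenoxy)benzene (E/Z mixture)
Conditions: CBr4, PPh3, CH2Cl2, 0 °C
Reagents that add atoms: carbon tetrabromide, BrC(Br)(Br)Br
Why: Appel reaction converts the primary benzylic alcohol into the bromide under neutral conditions compatible with the stilbene and the MOM acetal.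

Step 8
Reactants: 11 ring B benzylic bromide
Product: 12 [3-(2-methoxy-4-{2-[4-methoxy-3-(methoxymethoxy)phenyl]ethenyl}phenoxy)benzyl]triphenylphosphonium bromide (E/Z mixture)
Conditions: PPh3, toluene, reflux
Reagents that add atoms: triphenylphosphine, c1ccc(cc1)P(c1ccccc1)c1ccccc1
Why: SN2 quaternisation of triphenylphosphine by the benzylic bromide, with no acid or base present to disturb the other groups.

Step 9
Reactants: 12 ring B phosphonium bromide; 13 4-fluoro-3-nitrobenzaldehyde
Product: 15 1-fluoro-4-{2-[3-(2-methoxy-4-{2-[4-methoxy-3-(methoxymethoxy)phenyl]ethenyl}phenoxy)phenyl]ethenyl}-2-nitrobenzene (E/Z mixture), via phosphorus ylide 14 (not isolated)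
Conditions: NaN(SiMe3)2 (slightly less than 1 equiv), THF, −78 °C; then 13, −78 to 0 °C
Reagents that add atoms: none
Why: Wittig olefination with the ylide preformed by a non-nucleophilic amide base so that no free base remains, carbonyl addition to the electron-poor aldehyde at low temperature being expected to outrun substitution of its activated fluoride.

Step 10
Reactants: 15 fluoronitro bis-stilbene
Product: 16 1-fluoro-4-{2-[3-(2-methoxy-4-{2-[4-methoxy-3-(methoxymethoxy)phenyl]ethyl}phenoxy)phenyl]ethyl}-2-nitrobenzene
Conditions: TsNHNH2 (excess, in portions), NaOAc, DME/H2O, reflux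
Reagents that add atoms: none
Why: Diimide reduction, in which diimide formed by base-promoted loss of sulfinate from the sulfonyl hydrazide transfers hydrogen concertedly to nonpolar C=C bonds only, so both stilbenes should be saturated while nitro group, aryl fluoride and MOM acetal persist.

Step 11
Reactants: 16 MOM-protected fluoronitro bis-bibenzyl
Product: 17 5-[2-(4-{3-[2-(4-fluoro-3-nitrophenyl)ethyl]phenoxy}-3-methoxyphenyl)ethyl]-2-methoxyphenol
Conditions: HCl (aq), MeOH/THF, 50 °C
Reagents that add atoms: none
Why: Acid-catalysed acetal cleavage (MOM removal) frees the ring D phenol under non-basic conditions, so the activated fluoride cannot react prematurely and the aryl methyl ethers remain.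

Step 12
Reactants: 17 open-chain ring D phenol carrying the 4-fluoro-3-nitrophenyl ring C
Product: 18 nitro di-O-methyl macrocycle (NO2 on ring C ortho to the new ether oxygen)
Conditions: K2CO3, DMF, 0.003 M (slow addition of 17), rt
Reagents that add atoms: none
Why: K2CO3 deprotonates the ring D phenol and the phenoxide adds to the fluorine-bearing carbon of ring C to give an anionic Meisenheimer complex whose charge is delocalised into the ortho nitro group, after which fluoride leaves and the arene is restored. The closest known reaction type is the intramolecular SNAr macroetherification of phenoxides with ortho-nitrofluoroarenes, an established entry to macrocyclic diaryl ethers in DMF at ambient temperature. The single ring formed is the 20-membered ring, closed end to end by attack of the ring D oxygen on ring C (O–C(aryl) bond), and the sp3 carbon of the sigma complex should ease the bend into the cyclophane. No stereocentre is created, and any planar chirality the nitro group might confer on ring C is of no consequence because the group is removed. The selectivity needed is ring closure over intermolecular etherification, secured by high dilution with slow addition; chemoselectivity is not in question because 17 has one free phenol (the ring A oxygen is a methyl ether) and one activated C–F bond.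

Step 13
Reactants: 18 nitro di-O-methyl macrocycle
Product: 19 amino di-O-methyl macrocycle (NH2 on ring C ortho to the ring D ether oxygen)
Conditions: H2 (1 atm), Pd/C (palladium metal on carbon), EtOAc/MeOH, rt
Reagents that add atoms: none
Why: Catalytic hydrogenation of the aromatic nitro group to the aniline; the macrocycle holds no other reducible group, since the C–F bond is gone and there are no alkenes or benzyl ethers.

Step 14
Reactants: 19 amino di-O-methyl macrocycle
Product: 21 di-O-methyl macrocycle (ring C unsubstituted), via arenediazonium chloride 20 (not isolated)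
Conditions: NaNO2, aq HCl, THF, 0 °C; then H3PO2 (50% aq), 0 °C to rt
Reagents that add atoms: none
Why: Diazotisation followed by hydrodediazoniation with hypophosphorous acid (hydrogen-atom transfer to the aryl radical) replaces the amino group by hydrogen; because the phenols are still methylated, azo coupling and nitrosation of the electron-rich rings should be suppressed.

Step 15
Reactants: 21 di-O-methyl macrocycle
Product: 22 target bisphenol macrocycle (CNP0329842.0)
Conditions: BBr3, CH2Cl2, −78 °C to rt; then H2O
Reagents that add atoms: none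
Why: Lewis-acid demethylation in which BBr3 coordinates each methyl ether oxygen and bromide removes the methyl group by SN2, whereas the diaryl ether bonds have no sp3 carbon to attack and survive; hydrolysis of the aryl borates gives the bisphenol.

**Compound list**

1 | 3-hydroxybenzyl alcohol | OCc1cccc(O)c1 | starting material
2 | 4-fluoro-3-methoxybenzaldehyde | COc1cc(C=O)ccc1F | starting material
3 | 4-[3-(hydroxymethyl)phenoxy]-3-methoxybenzaldehyde | COc1cc(C=O)ccc1Oc1cccc(CO)c1 | intermediate
4 | isovanillin (3-hydroxy-4-methoxybenzaldehyde) | COc1ccc(C=O)cc1O | starting material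
5 | 4-methoxy-3-(methoxymethoxy)benzaldehyde | COCOc1cc(C=O)ccc1OC | intermediate
6 | [4-methoxy-3-(methoxymethoxy)phenyl]methanol | COCOc1cc(CO)ccc1OC | intermediate
7 | 4-(bromomethyl)-1-methoxy-2-(methoxymethoxy)benzene | COCOc1cc(CBr)ccc1OC | intermediate
8 | [4-methoxy-3-(methoxymethoxy)benzyl]triphenylphosphonium bromide | COCOc1cc(C[P+](c2ccccc2)(c2ccccc2)c2ccccc2)ccc1OC.[Br-] | intermediate
9 | [4-methoxy-3-(methoxymethoxy)benzylidene]triphenylphosphorane (ylide, not isolated) | COCOc1cc(C=P(c2ccccc2)(c2ccccc2)c2ccccc2)ccc1OC | intermediate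
10 | [3-(2-methoxy-4-{2-[4-methoxy-3-(methoxymethoxy)phenyl]ethenyl}phenoxy)phenyl]methanol, E/Z mixture | COCOc1cc(C=Cc2ccc(Oc3cccc(CO)c3)c(OC)c2)ccc1OC | intermediate
11 | 1-(bromomethyl)-3-(2-methoxy-4-{2-[4-methoxy-3-(methoxymethoxy)phenyl]ethenyl}phenoxy)benzene, E/Z mixture | COCOc1cc(C=Cc2ccc(Oc3cccc(CBr)c3)c(OC)c2)ccc1OC | intermediate
12 | [3-(2-methoxy-4-{2-[4-methoxy-3-(methoxymethoxy)phenyl]ethenyl}phenoxy)benzyl]triphenylphosphonium bromide, E/Z mixture | COCOc1cc(C=Cc2ccc(Oc3cccc(C[P+](c4ccccc4)(c4ccccc4)c4ccccc4)c3)c(OC)c2)ccc1OC.[Br-] | intermediate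
13 | 4-fluoro-3-nitrobenzaldehyde | O=Cc1ccc(F)c(c1)[N+](=O)[O-] | starting material
14 | ylide of 12, [3-(2-methoxy-4-{2-[4-methoxy-3-(methoxymethoxy)phenyl]ethenyl}phenoxy)benzylidene]triphenylphosphorane (not isolated) | COCOc1cc(C=Cc2ccc(Oc3cccc(C=P(c4ccccc4)(c4ccccc4)c4ccccc4)c3)c(OC)c2)ccc1OC | intermediate
15 | 1-fluoro-4-{2-[3-(2-methoxy-4-{2-[4-methoxy-3-(methoxymethoxy)phenyl]ethenyl}phenoxy)phenyl]ethenyl}-2-nitrobenzene, E/Z mixture | COCOc1cc(C=Cc2ccc(Oc3cccc(C=Cc4ccc(F)c(c4)[N+](=O)[O-])c3)c(OC)c2)ccc1OC | intermediate
16 | 1-fluoro-4-{2-[3-(2-methoxy-4-{2-[4-methoxy-3-(methoxymethoxy)phenyl]ethyl}phenoxy)phenyl]ethyl}-2-nitrobenzene | COCOc1cc(CCc2ccc(Oc3cccc(CCc4ccc(F)c(c4)[N+](=O)[O-])c3)c(OC)c2)ccc1OC | intermediate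
17 | 5-[2-(4-{3-[2-(4-fluoro-3-nitrophenyl)ethyl]phenoxy}-3-methoxyphenyl)ethyl]-2-methoxyphenol | COc1ccc(CCc2ccc(Oc3cccc(CCc4ccc(F)c(c4)[N+](=O)[O-])c3)c(OC)c2)cc1O | intermediate
18 | nitro di-O-methyl macrocycle: 20-membered ring A–O–ring B–CH2CH2–ring C–O–ring D–CH2CH2 cyclophane, OMe on ring A ortho to the ring B ether oxygen, OMe on ring D ortho to the ring C ether oxygen and para to its benzylic carbon, NO2 on ring C ortho to the ring D ether oxygen | COc1cc2ccc1Oc1cccc(c1)CCc1ccc(c(c1)[N+](=O)[O-])Oc1cc(ccc1OC)CC2 | intermediate
19 | amino di-O-methyl macrocycle: as 18 with NH2 in place of NO2 | COc1cc2ccc1Oc1cccc(c1)CCc1ccc(c(N)c1)Oc1cc(ccc1OC)CC2 | intermediate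
20 | arenediazonium chloride of 19 (not isolated) | COc1cc2ccc1Oc1cccc(c1)CCc1ccc(c([N+]#N)c1)Oc1cc(ccc1OC)CC2.[Cl-] | intermediate
21 | di-O-methyl macrocycle: as 18 with H in place of NO2 | COc1cc2ccc1Oc1cccc(c1)CCc1ccc(cc1)Oc1cc(ccc1OC)CC2 | intermediate
22 | target bisphenol macrocycle (CNP0329842.0): as 21 with both OMe groups as OH | Oc1cc2ccc1Oc1cccc(c1)CCc1ccc(cc1)Oc1cc(ccc1O)CC2 | target

**Count**

Total step count: 15. Longest linear sequence: 14 steps (steps 2 to 15, from isovanillin 4 to 22).

**Steps most likely to fail, with fallbacks**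

Step 12. Intermolecular etherification could outrun ring closure, or the chain might fold too slowly for the substitution to proceed cleanly. The same O–C(ring C) bond would then be made by a copper-catalysed Ullmann etherification. Setting out from phosphonium salt 12, its ylide 14 would be condensed with 4-bromobenzaldehyde (NaN(SiMe3)2, THF) to give the bromo bis-stilbene F1. Diimide reduction (TsNHNH2, NaOAc, DME/H2O), which spares the C–Br bond, would give the bis-bibenzyl aryl bromide F2, and HCl in MeOH/THF would release the bromo phenol F3. Cyclisation with CuI, N,N-dimethylglycine and Cs2CO3 in dioxane at 90 °C under high dilution would deliver the di-O-methyl macrocycle 21 directly, where the route resumes at step 15; steps 13 and 14 are then not needed.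

Step 9. The ylide or traces of base could attack the doubly activated C–F carbon of 13, or transfer an electron to the nitroarene, in competition with carbonyl addition. The polarity of the olefination would then be reversed. Setting out from alcohol 10, MnO2 in CH2Cl2 would give the ring B aldehyde F4. Commercially available 4-fluoro-3-nitrobenzyl bromide and PPh3 in toluene would give (4-fluoro-3-nitrobenzyl)triphenylphosphonium bromide F5. A Wittig reaction of F4 with F5 under mild solid–liquid conditions (K2CO3, 18-crown-6, CH2Cl2, reflux) would give the bis-stilbene 15, where the route resumes at step 10. In the ylide of F5 the carbanion lies para to fluorine and should deactivate it towards substitution.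

Step 10. Sulfinate or the hydrazide could displace the activated fluoride during prolonged heating, or saturation of the two stilbenes could remain incomplete. The second two-carbon bridge would then be built already saturated by a B-alkyl Suzuki–Miyaura coupling. Setting out from alcohol 10, hydrogenation (H2, Pd/C, EtOAc) before any nitro group is present would give the saturated alcohol F6, and MnO2 would give the aldehyde F7. Wittig methylenation (Ph3PCH3Br, KOtBu, THF) would give the styrene F8, and hydroboration with 9-BBN in THF would give the B-alkyl borane F9. Coupling of F9 in the same flask with 4-bromo-1-fluoro-2-nitrobenzene (PdCl2(dppf), K3PO4, THF/DMF, 50 °C) would give 16, where the route resumes at step 11.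

**Further compounds**

F1 | step 12 | 1-bromo-4-{2-[3-(2-methoxy-4-{2-[4-methoxy-3-(methoxymethoxy)phenyl]ethenyl}phenoxy)phenyl]ethenyl}benzene, E/Z mixture | COCOc1cc(C=Cc2ccc(Oc3cccc(C=Cc4ccc(Br)cc4)c3)c(OC)c2)ccc1OC
F2 | step 12 | 1-bromo-4-{2-[3-(2-methoxy-4-{2-[4-methoxy-3-(methoxymethoxy)phenyl]ethyl}phenoxy)phenyl]ethyl}benzene | COCOc1cc(CCc2ccc(Oc3cccc(CCc4ccc(Br)cc4)c3)c(OC)c2)ccc1OC
F3 | step 12 | 5-[2-(4-{3-[2-(4-bromophenyl)ethyl]phenoxy}-3-methoxyphenyl)ethyl]-2-methoxyphenol | COc1ccc(CCc2ccc(Oc3cccc(CCc4ccc(Br)cc4)c3)c(OC)c2)cc1O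
F4 | step 9 | 3-(2-methoxy-4-{2-[4-methoxy-3-(methoxymethoxy)phenyl]ethenyl}phenoxy)benzaldehyde, E/Z mixture | COCOc1cc(C=Cc2ccc(Oc3cccc(C=O)c3)c(OC)c2)ccc1OC
F5 | step 9 | (4-fluoro-3-nitrobenzyl)triphenylphosphonium bromide | [O-][N+](=O)c1cc(C[P+](c2ccccc2)(c2ccccc2)c2ccccc2)ccc1F.[Br-]
F6 | step 10 | [3-(2-methoxy-4-{2-[4-methoxy-3-(methoxymethoxy)phenyl]ethyl}phenoxy)phenyl]methanol | COCOc1cc(CCc2ccc(Oc3cccc(CO)c3)c(OC)c2)ccc1OC
F7 | step 10 | 3-(2-methoxy-4-{2-[4-methoxy-3-(methoxymethoxy)phenyl]ethyl}phenoxy)benzaldehyde | COCOc1cc(CCc2ccc(Oc3cccc(C=O)c3)c(OC)c2)ccc1OC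
F8 | step 10 | 1-ethenyl-3-(2-methoxy-4-{2-[4-methoxy-3-(methoxymethoxy)phenyl]ethyl}phenoxy)benzene | COCOc1cc(CCc2ccc(Oc3cccc(C=C)c3)c(OC)c2)ccc1OC
F9 | step 10 | 9-{2-[3-(2-methoxy-4-{2-[4-methoxy-3-(methoxymethoxy)phenyl]ethyl}phenoxy)phenyl]ethyl}-9-borabicyclo[3.3.1]nonane | COCOc1cc(CCc2ccc(Oc3cccc(CCB4C5CCCC4CCC5)c3)c(OC)c2)ccc1OC
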